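**Plan**

- Numbering: naphthalene C1 (aryl ring C), C2 (OH), C3 (CHO), C4 (H), C7 (OH), C8 (OMe). Ring A is the C4a–C8a benzo ring and ring B is C1–C4.
- Retrosynthesis: the C7 phenol is masked as an isopropyl ether, the C3 aldehyde comes from a methyl ester and the C2 hydroxyl from a C2 bromide. Ring B is then cut at C1–C2 and C3–C4 (with water restored across C4/C1), giving an ortho-benzylbenzaldehyde and methyl 3-bromopropiolate.
- Enabling feature: C1 and C4 are both benzylic to ring A. A 2-benzylbenzaldehyde therefore already holds C1, C8a, C4a and C4 as a latent hydroxy-diene that needs only the two-carbon unit C2–C3.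
- Forward order: ring A is bought as O-isopropylvanillin and iodinated at the carbon that becomes C8a. Ring C is attached through the future C1 methylene by Negishi coupling, and ring B is closed last by photoenolization, [4+2] cycloaddition and dehydration. Bromide-to-hydroxyl exchange, ester-to-aldehyde adjustment and deprotection follow.
- Stereochemistry: the target has no stereocentre. The two sp3 centres formed in the cycloaddition are removed by the dehydration.

Key step: step 4

Remark: the C7 phenol is carried as an isopropyl ether because an aryl benzyl ether would be at risk of benzylic deprotonation and Wittig rearrangement under the excess n-BuLi of step 1; compounds 1, 5 and 8 are assumed to be purchased.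

**Route**

Step 1
Reactants: 1 4-isopropoxy-3-methoxybenzaldehyde (O-isopropylvanillin)
Product: 4 2-iodo-4-isopropoxy-3-methoxybenzaldehyde, via lithium α-amino alkoxide 2 (not isolated), via C2-lithiated α-amino alkoxide 3 (not isolated)
Conditions: HN(Me)CH2CH2NMe2, n-BuLi, THF, −20 °C; then n-BuLi (3 equiv), −20 °C; I2, −78 °C → rt; H2O, aq. Na2S2O3
Reagents that add atoms: iodine, II
Why: α-amino alkoxide-directed ortho-lithiation, in which the lithium amide adds to the aldehyde to mask it and the resulting chelating alkoxide, together with the C3 methoxy group, should direct n-BuLi to the doubly flanked C2 position, while the bulky isopropyl ether is a poor director and inert to the base; iodine quench and hydrolysis of the hemiaminal return the aldehyde.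

Step 2
Reactants: 4 2-iodo-4-isopropoxy-3-methoxybenzaldehyde; 5 3,4-dimethoxybenzyl chloride
Product: 7 2-(3,4-dimethoxybenzyl)-4-isopropoxy-3-methoxybenzaldehyde, via 3,4-dimethoxybenzylzinc chloride 6 (not isolated)
Conditions: 5, Zn dust, LiCl, THF, 25 °C; then 4, Pd(OAc)2 (2 mol %), SPhos (4 mol %), THF, 25 °C, slow addition of the zinc reagent
Reagents that add atoms: none
Why: Negishi cross-coupling, in which LiCl-assisted zinc insertion into the benzylic chloride gives the benzylzinc reagent with little homocoupling and the zerovalent palladium/SPhos catalyst should couple the di-ortho-substituted aryl iodide faster than the organozinc adds to the electron-rich aldehyde.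

Step 3
Reactants: 8 methyl propiolate
Product: 9 methyl 3-bromopropiolate
Conditions: NBS, AgNO3 (10 mol %), acetone, 25 °C; used as a solution after filtration and careful concentration
Reagents that add atoms: N-bromosuccinimide, O=C1CCC(=O)N1Br
Why: silver-catalysed electrophilic bromination of a terminal alkyne through the silver acetylide, the standard preparation of 1-bromoalkynes and tolerant of the ester.

Step 4
Reactants: 7 2-(3,4-dimethoxybenzyl)-4-isopropoxy-3-methoxybenzaldehyde; 9 methyl 3-bromopropiolate
Product: 12 methyl 3-bromo-4-(3,4-dimethoxyphenyl)-6-isopropoxy-5-methoxy-2-naphthoate (target numbering: 1-aryl, 2-bromo, 3-ester, 7-isopropoxy, 8-methoxy), via (E)-hydroxy-o-quinodimethane 10 (not isolated), via dihydronaphthalenol cycloadduct 11 (not isolated)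
Conditions: hν (350–365 nm, Pyrex), 9 (3 equiv), degassed toluene, 25 °C; then lamp off, p-TsOH·H2O (10 mol %), 60 °C
Reagents that add atoms: none
Why: Excitation of the aryl aldehyde is followed by 1,5-hydrogen transfer from the doubly benzylic methylene to the carbonyl oxygen, and the biradical relaxes to the (E)-hydroxy-o-quinodimethane 10, a diene spanning C4, C4a, C8a and C1. The closest known reaction type is the photoenolization/Diels–Alder reaction of ortho-alkyl aryl aldehydes with electron-poor alkynes followed by dehydration to naphthalenes, applied here to a haloalkynoate. Ring B closes by an intermolecular suprafacial [4+2] cycloaddition that forms C1–C2 and C3–C4 and restores the aromaticity of ring A, which drives the reaction. The two sp3 centres of 11 (C1 and C4) are not controlled and need not be, because acid-promoted 1,4-loss of water (OH from C4, H from C1) removes both and aromatises ring B. The selectivity required is regiochemical: the enol oxygen on C4 makes C1 the nucleophilic diene terminus, so C1 should bond to the bromine-bearing β-carbon of the ynoate and place the ester on C3 next to the carbinol carbon, the usual ortho orientation of 1-oxygenated dienes. Irradiation above 340 nm is meant to excite only the aldehyde and spare the C–Br bond of 9, and the acid is added after the lamp is off so that the bromonaphthalene is not exposed to light.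

Step 5
Reactants: 12 methyl 3-bromo-4-(3,4-dimethoxyphenyl)-6-isopropoxy-5-methoxy-2-naphthoate
Product: 14 4-(3,4-dimethoxyphenyl)-3-hydroxy-6-isopropoxy-5-methoxy-2-naphthoic acid, via potassium bromonaphthoate 13 (not isolated)
Conditions: KOH (6 equiv), DMSO–H2O (1:1), 80 °C; then Cu2O (10 mol %), 1,10-phenanthroline (20 mol %), 110 °C, Ar; aq. HCl
Reagents that add atoms: potassium hydroxide, [K+].[OH-]
Why: ester saponification followed in the same pot by Ullmann-type copper-catalysed hydroxylation, in which the ortho carboxylate binds monovalent copper and accelerates displacement of the neighbouring bromide by hydroxide, the classical reactivity of 2-halobenzoic acids.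

Step 6
Reactants: 14 4-(3,4-dimethoxyphenyl)-3-hydroxy-6-isopropoxy-5-methoxy-2-naphthoic acid
Product: 15 1-(3,4-dimethoxyphenyl)-3-(hydroxymethyl)-7-isopropoxy-8-methoxynaphthalen-2-ol
Conditions: LiAlH4 (excess), THF, 0 → 65 °C; aq. potassium sodium tartrate work-up
Reagents that add atoms: none
Why: hydride reduction of a salicylic-type acid to the salicyl alcohol, the standard treatment of 3-hydroxy-2-naphthoic acids, with the aryl ethers inert to the reagent.

Step 7
Reactants: 15 1-(3,4-dimethoxyphenyl)-3-(hydroxymethyl)-7-isopropoxy-8-methoxynaphthalen-2-ol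
Product: 16 4-(3,4-dimethoxyphenyl)-3-hydroxy-6-isopropoxy-5-methoxy-2-naphthaldehyde
Conditions: activated MnO2 (excess), CH2Cl2, 25 °C
Reagents that add atoms: none
Why: chemoselective heterogeneous oxidation of a benzylic alcohol by MnO2, which should stop at the hydrogen-bonded ortho-hydroxy aldehyde and leave the naphthol untouched, as in the preparation of 3-hydroxy-2-naphthaldehyde.

Step 8
Reactants: 16 4-(3,4-dimethoxyphenyl)-3-hydroxy-6-isopropoxy-5-methoxy-2-naphthaldehyde
Product: 17 vitrofolal B, 4-(3,4-dimethoxyphenyl)-3,6-dihydroxy-5-methoxy-2-naphthaldehyde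
Conditions: BCl3 (3 equiv), CH2Cl2, −78 → 0 °C; then H2O
Reagents that add atoms: none
Why: Lewis-acid cleavage of a secondary alkyl aryl ether, in which BCl3 ionises the isopropyl–oxygen bond far faster at low temperature than it attacks aryl methyl ethers, an established selectivity; no methoxy group sits ortho to the carbonyl where chelation could assist its loss.

**Compound list**

1 | 4-isopropoxy-3-methoxybenzaldehyde | O=Cc1ccc(OC(C)C)c(OC)c1 | starting material
2 | lithium α-amino alkoxide from 1 and lithium N,N,N'-trimethylethylenediamide (racemic at the hemiaminal carbon) | [Li]OC(N(C)CCN(C)C)c1ccc(OC(C)C)c(OC)c1 | intermediate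
3 | C2-lithiated α-amino alkoxide (racemic) | [Li]OC(N(C)CCN(C)C)c1ccc(OC(C)C)c(OC)c1[Li] | intermediate
4 | 2-iodo-4-isopropoxy-3-methoxybenzaldehyde | O=Cc1ccc(OC(C)C)c(OC)c1I | intermediate
5 | 3,4-dimethoxybenzyl chloride | COc1ccc(CCl)cc1OC | starting material
6 | 3,4-dimethoxybenzylzinc chloride | COc1ccc(C[Zn]Cl)cc1OC | intermediate
7 | 2-(3,4-dimethoxybenzyl)-4-isopropoxy-3-methoxybenzaldehyde | O=Cc1ccc(OC(C)C)c(OC)c1Cc1ccc(OC)c(OC)c1 | intermediate
8 | methyl propiolate | C#CC(=O)OC | starting material
9 | methyl 3-bromopropiolate | COC(=O)C#CBr | intermediate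
10 | (E)-dienol 6-(3,4-dimethoxybenzylidene)-5-(hydroxymethylidene)-2-isopropoxy-1-methoxycyclohexa-1,3-diene (enol geometry E, benzylidene geometry not defined) | O/C=C1\C=CC(OC(C)C)=C(OC)C1=Cc1ccc(OC)c(OC)c1 | intermediate
11 | methyl 3-bromo-4-(3,4-dimethoxyphenyl)-1-hydroxy-6-isopropoxy-5-methoxy-1,4-dihydronaphthalene-2-carboxylate (racemic, configuration at the two sp3 carbons not defined) | COC(=O)C1=C(Br)C(c2ccc(OC)c(OC)c2)c2c(ccc(OC(C)C)c2OC)C1O | intermediate
12 | methyl 3-bromo-4-(3,4-dimethoxyphenyl)-6-isopropoxy-5-methoxy-2-naphthoate | COC(=O)c1cc2ccc(OC(C)C)c(OC)c2c(-c2ccc(OC)c(OC)c2)c1Br | intermediate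
13 | potassium 3-bromo-4-(3,4-dimethoxyphenyl)-6-isopropoxy-5-methoxy-2-naphthoate | [K+].[O-]C(=O)c1cc2ccc(OC(C)C)c(OC)c2c(-c2ccc(OC)c(OC)c2)c1Br | intermediate
14 | 4-(3,4-dimethoxyphenyl)-3-hydroxy-6-isopropoxy-5-methoxy-2-naphthoic acid | OC(=O)c1cc2ccc(OC(C)C)c(OC)c2c(-c2ccc(OC)c(OC)c2)c1O | intermediate
15 | 1-(3,4-dimethoxyphenyl)-3-(hydroxymethyl)-7-isopropoxy-8-methoxynaphthalen-2-ol | OCc1cc2ccc(OC(C)C)c(OC)c2c(-c2ccc(OC)c(OC)c2)c1O | intermediate
16 | 4-(3,4-dimethoxyphenyl)-3-hydroxy-6-isopropoxy-5-methoxy-2-naphthaldehyde | O=Cc1cc2ccc(OC(C)C)c(OC)c2c(-c2ccc(OC)c(OC)c2)c1O | intermediate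
17 | vitrofolal B, 4-(3,4-dimethoxyphenyl)-3,6-dihydroxy-5-methoxy-2-naphthaldehyde | COc1ccc(-c2c(O)c(C=O)cc3ccc(O)c(OC)c23)cc1OC | target

**Step count and risks**

Total step count: 8. Longest linear sequence: 7 steps (steps 1, 2, 4, 5, 6, 7, 8); step 3 is a one-step side branch.

Steps most likely to fail:

1. Step 4. The bromoalkynoate may quench the excited aldehyde or lose bromine under irradiation, or the photoenol may revert to the aldehyde faster than the hindered C1 terminus is trapped. The fallback separates the photochemistry from the cycloaddition. It sets out from 7, which is irradiated (350 nm) in SO2-saturated benzene so that the photoenol is captured by cheletropic addition as 3-(3,4-dimethoxyphenyl)-1-hydroxy-5-isopropoxy-4-methoxy-1,3-dihydrobenzo[c]thiophene 2,2-dioxide F1 (mixture of diastereomers). Heating this sulfone with 9 in toluene at about 90 °C in the dark should extrude SO2, regenerate the (E)-dienol thermally and give the cycloadduct. Acid dehydration with p-TsOH then returns the route to 12.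

2. Step 5. Substitution of the bromide may stall because C2 is flanked by the C1 aryl group and the carboxylate, with protodebromination taking over at the temperature needed. The fallback replaces the copper C–O coupling by C–B bond formation and oxidation. It sets out from 12, which under Miyaura borylation (B2pin2, KOAc, Pd(OAc)2, SPhos, dioxane, 100 °C) should give methyl 4-(3,4-dimethoxyphenyl)-6-isopropoxy-5-methoxy-3-(4,4,5,5-tetramethyl-1,3,2-dioxaborolan-2-yl)-2-naphthoate F2. Oxidation with NaBO3·4H2O in THF–H2O should give methyl 4-(3,4-dimethoxyphenyl)-3-hydroxy-6-isopropoxy-5-methoxy-2-naphthoate F3. LiAlH4 reduction of this hydroxy ester rejoins the route at 15.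

3. Step 1. Lithiation may be incomplete or may drift to C6, and any aldehyde released from the amino alkoxide would be attacked by n-BuLi. The fallback uses a preformed, isolable directing group. It sets out from 1, which is condensed with cyclohexylamine (toluene, molecular sieves) to (E)-N-cyclohexyl-1-(4-isopropoxy-3-methoxyphenyl)methanimine F4. Treatment with n-BuLi in THF at −78 °C should lithiate the position between the imine and the methoxy group to give (E)-N-cyclohexyl-1-(2-lithio-4-isopropoxy-3-methoxyphenyl)methanimine F5. Iodine quench gives (E)-N-cyclohexyl-1-(2-iodo-4-isopropoxy-3-methoxyphenyl)methanimine F6, and hydrolysis with dilute aqueous HCl rejoins the route at 4.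

**Further compounds**

F1 | step 4 | 3-(3,4-dimethoxyphenyl)-1-hydroxy-5-isopropoxy-4-methoxy-1,3-dihydrobenzo[c]thiophene 2,2-dioxide (mixture of diastereomers) | OC1c2ccc(OC(C)C)c(OC)c2C(c2ccc(OC)c(OC)c2)S1(=O)=O
F2 | step 5 | methyl 4-(3,4-dimethoxyphenyl)-6-isopropoxy-5-methoxy-3-(4,4,5,5-tetramethyl-1,3,2-dioxaborolan-2-yl)-2-naphthoate | COC(=O)c1cc2ccc(OC(C)C)c(OC)c2c(-c2ccc(OC)c(OC)c2)c1B3OC(C)(C)C(C)(C)O3
F3 | step 5 | methyl 4-(3,4-dimethoxyphenyl)-3-hydroxy-6-isopropoxy-5-methoxy-2-naphthoate | COC(=O)c1cc2ccc(OC(C)C)c(OC)c2c(-c2ccc(OC)c(OC)c2)c1O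
F4 | step 1 | (E)-N-cyclohexyl-1-(4-isopropoxy-3-methoxyphenyl)methanimine | CC(C)Oc1ccc(/C=N/C2CCCCC2)cc1OC
F5 | step 1 | (E)-N-cyclohexyl-1-(2-lithio-4-isopropoxy-3-methoxyphenyl)methanimine | CC(C)Oc1ccc(/C=N/C2CCCCC2)c([Li])c1OC
F6 | step 1 | (E)-N-cyclohexyl-1-(2-iodo-4-isopropoxy-3-methoxyphenyl)methanimine | CC(C)Oc1ccc(/C=N/C2CCCCC2)c(I)c1OC
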